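The synthesis rests on the C9–C10 bond of ring B (C5–C10, labdane numbering). A monocyclic precursor carries ring A as a cyclohexene (C1=C10), the C5 stereocentre and a C6–C7–C8(CO2t-Bu)=C9 chain with an acetate on C7. Iron-hydride hydrogen atom transfer to C1 makes the tertiary C10 radical, which closes ring B by 6-endo addition to C9; loss of the C7 acetate then leaves the C7=C8 ester. One operation forms ring B, the quaternary C10 and C9. It exploits that C10 is fully substituted and flanked by a ring-A alkene, and that C9 is beta to the C8 carboxyl.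

Key step: step 6

Remark: atoms carry labdane numbers (ring A = C1–C5 and C10, ring B = C5–C10, C17 = carboxyl on C8, C11–C16 = side chain, C20 = methyl on C10); the SMILES is read as the ent-labdane with 5R,6S,9S,10S, a 12E diene and the acetate on the same face as the C10 methyl.

Step 1
Reactants: 1 2,4,4-trimethylcyclohex-2-en-1-one
Product: 2 (S)-2,4,4-trimethylcyclohex-2-en-1-ol
Conditions: (R)-2-methyl-CBS-oxazaborolidine (10 mol %), BH3·SMe2, THF, −20 °C; then MeOH
Reagents that add atoms: none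
Why: Corey–Bakshi–Shibata reduction, in which the oxazaborolidine binds the ketone with the methyl-bearing alkenyl arm as the large group and delivers hydride to the face that, on the usual model, gives the S carbinol at C1.

Step 2
Reactants: 2 (S)-2,4,4-trimethylcyclohex-2-en-1-ol
Product: 4 2-[(1R)-2,6,6-trimethylcyclohex-2-en-1-yl]acetaldehyde, via allyl vinyl ether 3 (not isolated)
Conditions: butyl vinyl ether, Pd(OCOCF3)2 (cat.), 4,7-diphenyl-1,10-phenanthroline (cat.), Et3N, 75 °C; evaporate; then toluene, 180 °C (sealed tube)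
Reagents that add atoms: butyl vinyl ether, C=COCCCC
Why: Transfer vinylation at divalent palladium followed by a thermal Claisen rearrangement, whose [3,3] shift is suprafacial on the ring, so the C1–O bond is traded for the C5–C6 bond on the same face; this sets C5 (R) and moves the alkene to C1=C10.

Step 3
Reactants: 5 4,4-diethoxybut-1-yne
Product: 7 tert-butyl 5,5-diethoxypent-2-ynoate, via lithium acetylide 6 (not isolated)
Conditions: n-BuLi, THF, −78 °C; then (t-BuOCO)2O, −78 to 0 °C
Reagents that add atoms: di-tert-butyl dicarbonate, CC(C)(C)OC(=O)OC(=O)OC(C)(C)C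
Why: Acylation of a lithium acetylide with the dicarbonate is a standard route to tert-butyl ynoates and forms no stereocentre.

Step 4
Reactants: 7 tert-butyl 5,5-diethoxypent-2-ynoate; 4 2-[(1R)-2,6,6-trimethylcyclohex-2-en-1-yl]acetaldehyde
Product: 9 tert-butyl (2Z)-5,5-diethoxy-2-{1-hydroxy-2-[(1R)-2,6,6-trimethylcyclohex-2-en-1-yl]ethyl}pent-2-enoate (both C7 epimers), via vinylalane 8 (not isolated)
Conditions: 7, i-Bu2AlH, N-methylmorpholine N-oxide, THF, 0 °C; then 4, 0 °C to rt; aqueous Rochelle salt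
Reagents that add atoms: none
Why: Vinylalumination (a Baylis–Hillman-type addition), in which syn hydroalumination of the ynoate puts aluminium on C8 and hydrogen on C9 and the vinylalane adds to the aldehyde with retention, so C11 ends up cis to the ester (2Z); the new C7 carbinol centre is left uncontrolled because step 6 removes it.

Step 5
Reactants: 9 tert-butyl (2Z)-5,5-diethoxy-2-{1-hydroxy-2-[(1R)-2,6,6-trimethylcyclohex-2-en-1-yl]ethyl}pent-2-enoate
Product: 10 tert-butyl (2Z)-2-{1-acetoxy-2-[(1R)-2,6,6-trimethylcyclohex-2-en-1-yl]ethyl}-5,5-diethoxypent-2-enoate (both C7 epimers)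
Conditions: Ac2O, pyridine, DMAP (cat.), CH2Cl2, 0 °C
Reagents that add atoms: acetic anhydride, CC(=O)OC(C)=O
Why: Standard acetylation turns the C7 hydroxyl into the leaving group for the later beta-elimination, run cold and briefly so that the allylic acetate does not transpose.

Step 6
Reactants: 10 tert-butyl (2Z)-2-{1-acetoxy-2-[(1R)-2,6,6-trimethylcyclohex-2-en-1-yl]ethyl}-5,5-diethoxypent-2-enoate
Product: 12 tert-butyl (1S,4aR,8aR)-1-(2,2-diethoxyethyl)-5,5,8a-trimethyl-1,4,4a,5,6,7,8,8a-octahydronaphthalene-2-carboxylate, via beta-acetoxy ester 11 (not isolated)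
Conditions: Fe(acac)3 (30 mol %), PhSiH3, EtOH/(CH2OH)2, 60 °C; then DBU, rt
Reagents that add atoms: none
Why: The iron hydride formed from Fe(acac)3 and PhSiH3 transfers a hydrogen atom to C1 of the electron-rich ring-A alkene (the electron-poor enoate is left alone), the tertiary C10 radical adds to C9 of the tethered Z-enoate, and the C8 radical is reduced and protonated to 11, from which DBU expels the C7 acetate (E1cB) to leave the C7=C8 ester. The closest known reaction type is the iron-hydride hydrogen-atom-transfer reductive olefin coupling (radical conjugate addition) in its intramolecular form, as used to close trans-decalins, followed by an ordinary beta-acetoxy ester elimination. Ring B (C5–C10) closes in a 6-endo-trig radical mode, favoured over 5-exo attack at C8 because only attack at the beta-carbon C9 gives the ester-stabilised radical. C10 is controlled by the C5 stereocentre: in the chair transition state the C5–C6 tether is equatorial and the new bond forms equatorially, away from the axial C4 methyl, so the C10 methyl becomes axial and anti to H5 (trans ring fusion). C9 is controlled by the alkene geometry: C11 is trans to C7 on the Z-enoate and is therefore equatorial in that chair, cis to the C10 methyl. The step needs chair rather than boat closure and ring closure faster than a second hydrogen transfer to the C10 radical; the unsubstituted C6 and the ester-activated acceptor favour both.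

Step 7
Reactants: 12 tert-butyl (1S,4aR,8aR)-1-(2,2-diethoxyethyl)-5,5,8a-trimethyl-1,4,4a,5,6,7,8,8a-octahydronaphthalene-2-carboxylate
Product: 13 tert-butyl (1S,4aR,8aS)-1-(2,2-diethoxyethyl)-5,5,8a-trimethyl-4-oxo-1,4,4a,5,6,7,8,8a-octahydronaphthalene-2-carboxylate
Conditions: Rh2(cap)4 (cap = caprolactamate, 1 mol %), t-BuOOH (70% in water), K2CO3, CH2Cl2, rt
Reagents that add atoms: tert-butyl hydroperoxide, CC(C)(C)OO
Why: Allylic oxidation by tert-butylperoxyl radicals under Rh2(cap)4 catalysis, a reaction known for cyclohex-1-enecarboxylates, should occur at the C6 methylene, whose allyl radical is conjugated through to the ester, and not at the tertiary C9–H shielded by the quaternary C10; C5 stays trans-fused.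

Step 8
Reactants: 13 tert-butyl (1S,4aR,8aS)-1-(2,2-diethoxyethyl)-5,5,8a-trimethyl-4-oxo-1,4,4a,5,6,7,8,8a-octahydronaphthalene-2-carboxylate
Product: 14 tert-butyl (1S,4S,4aR,8aS)-1-(2,2-diethoxyethyl)-4-hydroxy-5,5,8a-trimethyl-1,4,4a,5,6,7,8,8a-octahydronaphthalene-2-carboxylate
Conditions: NaBH4, CeCl3·7H2O, MeOH, −78 °C
Reagents that add atoms: none
Why: Luche reduction, in which the cerium-modified borohydride adds 1,2 to the C6 ketone from the face away from the axial C4 and C10 methyl groups, so the new hydroxyl is axial and cis to the C10 methyl (6S in labdane numbering).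

Step 9
Reactants: 14 tert-butyl (1S,4S,4aR,8aS)-1-(2,2-diethoxyethyl)-4-hydroxy-5,5,8a-trimethyl-1,4,4a,5,6,7,8,8a-octahydronaphthalene-2-carboxylate
Product: 15 tert-butyl (1S,4S,4aR,8aS)-4-acetoxy-1-(2,2-diethoxyethyl)-5,5,8a-trimethyl-1,4,4a,5,6,7,8,8a-octahydronaphthalene-2-carboxylate
Conditions: Ac2O, DMAP, pyridine, 40 °C
Reagents that add atoms: acetic anhydride, CC(=O)OC(C)=O
Why: DMAP-catalysed acetylation of the hindered axial alcohol installs the C6 acetate of the target without touching the tert-butyl ester or the acetal.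

Step 10
Reactants: 15 tert-butyl (1S,4S,4aR,8aS)-4-acetoxy-1-(2,2-diethoxyethyl)-5,5,8a-trimethyl-1,4,4a,5,6,7,8,8a-octahydronaphthalene-2-carboxylate
Product: 16 (1S,4S,4aR,8aS)-4-acetoxy-5,5,8a-trimethyl-1-(2-oxoethyl)-1,4,4a,5,6,7,8,8a-octahydronaphthalene-2-carboxylic acid
Conditions: CF3CO2H, CH2Cl2, H2O, 0 °C to rt
Reagents that add atoms: water, O
Why: Acidolysis, in which trifluoroacetic acid cleaves the tert-butyl ester by loss of 2-methylpropene and, with water, hydrolyses the diethyl acetal to the C12 aldehyde, while the acetate on the electron-poor allylic C6 should not ionise.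

Step 11
Reactants: 16 (1S,4S,4aR,8aS)-4-acetoxy-5,5,8a-trimethyl-1-(2-oxoethyl)-1,4,4a,5,6,7,8,8a-octahydronaphthalene-2-carboxylic acid
Product: 17 (1S,4S,4aR,8aS)-4-acetoxy-5,5,8a-trimethyl-1-[(2E)-3-methyl-4-oxobut-2-en-1-yl]-1,4,4a,5,6,7,8,8a-octahydronaphthalene-2-carboxylic acid
Conditions: Ph3P=C(CH3)CHO (3 equiv), toluene, 80 °C; then aqueous citric acid
Reagents that add atoms: 2-(triphenylphosphoranylidene)propanal, CC(C=O)=P(c1ccccc1)(c1ccccc1)c1ccccc1
Why: Wittig reaction with the stabilised formyl ylide should give the trisubstituted enal with the E geometry (C11 trans to C14) typical of such ylides, the excess ylide allowing for the part that the free acid protonates.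

Step 12
Reactants: 17 (1S,4S,4aR,8aS)-4-acetoxy-5,5,8a-trimethyl-1-[(2E)-3-methyl-4-oxobut-2-en-1-yl]-1,4,4a,5,6,7,8,8a-octahydronaphthalene-2-carboxylic acid
Product: 18 (1S,4S,4aR,8aS)-4-acetoxy-5,5,8a-trimethyl-1-[(2E)-3-methylpenta-2,4-dien-1-yl]-1,4,4a,5,6,7,8,8a-octahydronaphthalene-2-carboxylic acid (CNP0294871.1)
Conditions: Ph3PCH3Br, KN(SiMe3)2 (excess), THF, −78 to 0 °C; then aqueous NaH2PO4
Reagents that add atoms: methyltriphenylphosphonium bromide, C[P+](c1ccccc1)(c1ccccc1)c1ccccc1.[Br-]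
Why: Wittig methylenation of the enal completes the 12E,14-diene; the excess base first forms the carboxylate, which shields C17 and the enoate, and the aldehyde should react far faster than the hindered acetate.

Compound list
1 | 2,4,4-trimethylcyclohex-2-en-1-one | CC1=CC(C)(C)CCC1=O | starting material
2 | (S)-2,4,4-trimethylcyclohex-2-en-1-ol | O[C@H]1CCC(C)(C)C=C1C | intermediate
3 | (1S)-2,4,4-trimethylcyclohex-2-en-1-yl vinyl ether | C=CO[C@H]1CCC(C)(C)C=C1C | intermediate
4 | 2-[(1R)-2,6,6-trimethylcyclohex-2-en-1-yl]acetaldehyde | O=CC[C@@H]1C(C)(C)CCC=C1C | intermediate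
5 | 4,4-diethoxybut-1-yne | C#CCC(OCC)OCC | starting material
6 | (4,4-diethoxybut-1-yn-1-yl)lithium | [Li]C#CCC(OCC)OCC | intermediate
7 | tert-butyl 5,5-diethoxypent-2-ynoate | CCOC(OCC)CC#CC(=O)OC(C)(C)C | intermediate
8 | tert-butyl (2E)-2-(diisobutylalumanyl)-5,5-diethoxypent-2-enoate (Al cis to the C9 hydrogen) | CC(C)C[Al](CC(C)C)/C(=C/CC(OCC)OCC)C(=O)OC(C)(C)C | intermediate
9 | tert-butyl (2Z)-5,5-diethoxy-2-{1-hydroxy-2-[(1R)-2,6,6-trimethylcyclohex-2-en-1-yl]ethyl}pent-2-enoate (both C7 epimers) | CCOC(OCC)C/C=C(\C(=O)OC(C)(C)C)C(O)C[C@@H]1C(C)(C)CCC=C1C | intermediate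
10 | tert-butyl (2Z)-2-{1-acetoxy-2-[(1R)-2,6,6-trimethylcyclohex-2-en-1-yl]ethyl}-5,5-diethoxypent-2-enoate (both C7 epimers) | CCOC(OCC)C/C=C(\C(=O)OC(C)(C)C)C(OC(C)=O)C[C@@H]1C(C)(C)CCC=C1C | intermediate
11 | tert-butyl (1R,4aR,8aS)-3-acetoxy-1-(2,2-diethoxyethyl)-5,5,8a-trimethyldecahydronaphthalene-2-carboxylate (epimers at labdane C7 and C8) | CCOC(OCC)C[C@@H]1C(C(=O)OC(C)(C)C)C(OC(C)=O)C[C@@H]2C(C)(C)CCC[C@@]12C | intermediate
12 | tert-butyl (1S,4aR,8aR)-1-(2,2-diethoxyethyl)-5,5,8a-trimethyl-1,4,4a,5,6,7,8,8a-octahydronaphthalene-2-carboxylate | CCOC(OCC)C[C@@H]1C(C(=O)OC(C)(C)C)=CC[C@@H]2C(C)(C)CCC[C@@]12C | intermediate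
13 | tert-butyl (1S,4aR,8aS)-1-(2,2-diethoxyethyl)-5,5,8a-trimethyl-4-oxo-1,4,4a,5,6,7,8,8a-octahydronaphthalene-2-carboxylate | CCOC(OCC)C[C@@H]1C(C(=O)OC(C)(C)C)=CC(=O)[C@@H]2C(C)(C)CCC[C@@]12C | intermediate
14 | tert-butyl (1S,4S,4aR,8aS)-1-(2,2-diethoxyethyl)-4-hydroxy-5,5,8a-trimethyl-1,4,4a,5,6,7,8,8a-octahydronaphthalene-2-carboxylate | CCOC(OCC)C[C@@H]1C(C(=O)OC(C)(C)C)=C[C@H](O)[C@@H]2C(C)(C)CCC[C@@]12C | intermediate
15 | tert-butyl (1S,4S,4aR,8aS)-4-acetoxy-1-(2,2-diethoxyethyl)-5,5,8a-trimethyl-1,4,4a,5,6,7,8,8a-octahydronaphthalene-2-carboxylate | CCOC(OCC)C[C@@H]1C(C(=O)OC(C)(C)C)=C[C@H](OC(C)=O)[C@@H]2C(C)(C)CCC[C@@]12C | intermediate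
16 | (1S,4S,4aR,8aS)-4-acetoxy-5,5,8a-trimethyl-1-(2-oxoethyl)-1,4,4a,5,6,7,8,8a-octahydronaphthalene-2-carboxylic acid | O=CC[C@@H]1C(C(=O)O)=C[C@H](OC(C)=O)[C@@H]2C(C)(C)CCC[C@@]12C | intermediate
17 | (1S,4S,4aR,8aS)-4-acetoxy-5,5,8a-trimethyl-1-[(2E)-3-methyl-4-oxobut-2-en-1-yl]-1,4,4a,5,6,7,8,8a-octahydronaphthalene-2-carboxylic acid | O=C/C(C)=C/C[C@@H]1C(C(=O)O)=C[C@H](OC(C)=O)[C@@H]2C(C)(C)CCC[C@@]12C | intermediate
18 | (1S,4S,4aR,8aS)-4-acetoxy-5,5,8a-trimethyl-1-[(2E)-3-methylpenta-2,4-dien-1-yl]-1,4,4a,5,6,7,8,8a-octahydronaphthalene-2-carboxylic acid (CNP0294871.1) | C=C/C(C)=C/C[C@@H]1C(C(=O)O)=C[C@H](OC(C)=O)[C@@H]2C(C)(C)CCC[C@@]12C | target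

Total step count: 12. Longest linear sequence: 11 steps (1 to 18 through steps 1, 2 and 4–12; step 3 lies on the side branch from 5).

Steps most likely to fail

Step 6. The C10 radical may take a second hydrogen atom (net hydrogenation of the ring alkene) before it closes the ring, or closure through a boat may erode the control at C9. The fallback makes the radical without a metal hydride. It sets out from 10: Mukaiyama hydration of the ring alkene (Co(acac)2, PhSiH3, O2, i-PrOH) should give the tertiary alcohol F1; acylation with methyl chlorooxoacetate (Et3N, DMAP) gives the methyl oxalate F2; CsOH (1 equiv, THF/H2O) gives the caesium oxalate F3. Visible-light photoredox decarboxylation of F3 (Ir[dF(CF3)ppy]2(dtbbpy)PF6, blue light, DME/DMF, water) releases the same C10 radical with no hydrogen-atom donor present; 6-endo addition, reduction to the ester enolate and loss of acetate bring the route back at 12.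

Step 7. Hydrogen abstraction may occur at the tertiary C9–H or at the acetal C–H instead of C6, or the product may be over-oxidised. The fallback is anionic and avoids C–H abstraction. It sets out from 12: LiN(i-Pr)2 with HMPA (THF, −78 °C) forms the extended ester enolate by loss of a C6 proton, and PhSeBr at C8 gives the deconjugated alpha-selenide F4. H2O2/pyridine oxidises selenium, and the [2,3]-sigmatropic shift of the allyl selenoxide gives the C6 alcohol F5 (either epimer). Dess–Martin periodinane then brings the route back at 13.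

Step 4. Aldehyde 4 may be reduced or enolised by aluminium hydride species, or the hindered vinylalane may add too slowly. The fallback uses a chromium vinyl nucleophile. It sets out from 7: Pd(PPh3)4-catalysed syn hydrostannation with Bu3SnH gives the alpha-stannyl enoate F6, and I2 gives the alpha-iodo enoate F7 with retention. Nozaki–Hiyama–Kishi coupling of F7 with 4 (CrCl2, NiCl2 cat., DMF) brings the route back at 9 with the same alkene geometry.

Further compounds
F1 | step 6 | tert-butyl (2Z)-2-{1-acetoxy-2-[(1R)-2-hydroxy-2,6,6-trimethylcyclohexyl]ethyl}-5,5-diethoxypent-2-enoate | CCOC(OCC)C/C=C(\C(=O)OC(C)(C)C)C(OC(C)=O)C[C@@H]1C(C)(C)CCCC1(C)O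
F2 | step 6 | tert-butyl (2Z)-2-{1-acetoxy-2-[(1R)-2-(methoxyoxalyloxy)-2,6,6-trimethylcyclohexyl]ethyl}-5,5-diethoxypent-2-enoate | CCOC(OCC)C/C=C(\C(=O)OC(C)(C)C)C(OC(C)=O)C[C@@H]1C(C)(C)CCCC1(C)OC(=O)C(=O)OC
F3 | step 6 | caesium salt of the oxalic half ester of F1 | CCOC(OCC)C/C=C(\C(=O)OC(C)(C)C)C(OC(C)=O)C[C@@H]1C(C)(C)CCCC1(C)OC(=O)C(=O)[O-].[Cs+]
F4 | step 7 | tert-butyl (1S,4aR,8aR)-1-(2,2-diethoxyethyl)-5,5,8a-trimethyl-2-(phenylselanyl)-1,2,4a,5,6,7,8,8a-octahydronaphthalene-2-carboxylate | CCOC(OCC)C[C@@H]1C(C(=O)OC(C)(C)C)([Se]c3ccccc3)C=C[C@@H]2C(C)(C)CCC[C@@]12C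
F5 | step 7 | tert-butyl (1S,4aR,8aS)-1-(2,2-diethoxyethyl)-4-hydroxy-5,5,8a-trimethyl-1,4,4a,5,6,7,8,8a-octahydronaphthalene-2-carboxylate (either C4 epimer) | CCOC(OCC)C[C@@H]1C(C(=O)OC(C)(C)C)=CC(O)[C@@H]2C(C)(C)CCC[C@@]12C
F6 | step 4 | tert-butyl (2E)-5,5-diethoxy-2-(tributylstannyl)pent-2-enoate | CCCC[Sn](CCCC)(CCCC)/C(=C/CC(OCC)OCC)C(=O)OC(C)(C)C
F7 | step 4 | tert-butyl (2E)-5,5-diethoxy-2-iodopent-2-enoate | CCOC(OCC)C/C=C(/I)C(=O)OC(C)(C)C
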